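## Retrosynthetic overview

1. The target is an 8–8'-linked dibenzylbutane. Lignan numbering is used: ring A is the guaiacyl ring carrying C7H2–C8H–C9H2OAc, ring B is the syringyl ring carrying C7'H2–C8'H–C9'H3. The last operations turn a C9 acyl group into CH2OAc and remove a C7' oxygen together with both O-benzyl groups in one hydrogenolysis.
2. Key disconnection C8–C8'. The enabling feature is that C8 is α to C9, which can be held as an imide carbonyl, and C8' is α to the benzylic carbon C7' of ring B, which can be held as an aryl ketone. The bond is therefore the central bond of a latent 1,4-dicarbonyl between two enolizable carbons, and C9' is simply the methyl group of a propiophenone.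
3. The bond is made by Fe(acac)3-mediated oxidative heterocoupling of two lithium enolates: that of the (R)-4-benzyloxazolidinone imide of O-benzyl dihydroferulic acid and that of O-benzyl propiosyringone. One operation joins the halves and sets C8 (auxiliary control) and C8'.
4. The imide comes from dihydroferulic acid in 2 steps, the ketone from syringaldehyde in 3 steps.
5. No ring is formed in the route; rings A and B are bought intact.

Key step: step 6

Remark on the chemistry: the two intermediates that carry an oxygen at C7' are expected as mixtures of C7' epimers and are drawn without configuration there; this centre becomes CH2 in the last step.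

## Route

Step 1
Reactants: 1 dihydroferulic acid (3-(4-hydroxy-3-methoxyphenyl)propanoic acid)
Product: 3 O-benzyl dihydroferulic acid (3-[4-(benzyloxy)-3-methoxyphenyl]propanoic acid), via benzyl ester benzyl ether 2 (not isolated)
Conditions: BnBr (2.2 equiv), K2CO3, DMF, 60 °C; then NaOH aq., MeOH, 60 °C; HCl aq.
Reagents that add atoms: benzyl bromide, BrCc1ccccc1; sodium hydroxide, [Na+].[OH-] (its oxygen ends in the carboxyl group)
Why: Williamson O-alkylation (SN2) benzylates both the phenoxide and the carboxylate, and saponification of the benzyl ester 2 in the same flask returns the acid while the aryl benzyl ether is stable to hydroxide.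

Step 2
Reactants: 3 O-benzyl dihydroferulic acid
Product: 5 (R)-4-benzyl-3-{3-[4-(benzyloxy)-3-methoxyphenyl]propanoyl}oxazolidin-2-one, via mixed pivalic anhydride 4 (not isolated)
Conditions: PivCl, Et3N, THF, −20 °C; then (R)-4-benzyloxazolidin-2-one, LiCl, −20 °C → rt
Reagents that add atoms: (R)-4-benzyloxazolidin-2-one, O=C1N[C@H](Cc2ccccc2)CO1; pivaloyl chloride, CC(C)(C)C(Cl)=O (its atoms stay in 4 only)
Why: Mixed-anhydride N-acylation of an oxazolidinone (LiCl/Et3N variant), in which the oxazolidinone attacks the less hindered acyl group of 4, the pivaloyl group serves only as leaving group and the stereocentre of the auxiliary is not touched.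

Step 3
Reactants: 6 syringaldehyde (4-hydroxy-3,5-dimethoxybenzaldehyde)
Product: 7 4-(benzyloxy)-3,5-dimethoxybenzaldehyde
Conditions: BnBr, K2CO3, DMF, 60 °C
Reagents that add atoms: benzyl bromide, BrCc1ccccc1
Why: Williamson ether synthesis on the hindered but acidic syringyl phenol, with the aldehyde inert to K2CO3.

Step 4
Reactants: 7 4-(benzyloxy)-3,5-dimethoxybenzaldehyde
Product: 8 1-[4-(benzyloxy)-3,5-dimethoxyphenyl]propan-1-ol (racemic)
Conditions: EtMgBr, THF, 0 °C; aqueous work-up
Reagents that add atoms: ethylmagnesium bromide, CC[Mg]Br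
Why: Grignard 1,2-addition to the aromatic aldehyde should give the secondary benzylic alcohol as a racemate, which is of no consequence because the carbinol is oxidized next.

Step 5
Reactants: 8 1-[4-(benzyloxy)-3,5-dimethoxyphenyl]propan-1-ol
Product: 9 1-[4-(benzyloxy)-3,5-dimethoxyphenyl]propan-1-one (O-benzyl propiosyringone)
Conditions: MnO2 (excess), CH2Cl2, rt
Reagents that add atoms: none
Why: MnO2 oxidation is selective for the electron-rich benzylic alcohol and leaves the benzyl ether untouched, giving the propiophenone whose ethyl group already holds C8' and the C9' methyl group.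

Step 6
Reactants: 5 (R)-4-benzyl-3-{3-[4-(benzyloxy)-3-methoxyphenyl]propanoyl}oxazolidin-2-one; 9 1-[4-(benzyloxy)-3,5-dimethoxyphenyl]propan-1-one (1.2 equiv)
Product: 12 (R)-4-benzyl-3-[(2S,3S)-2-[4-(benzyloxy)-3-methoxybenzyl]-4-[4-(benzyloxy)-3,5-dimethoxyphenyl]-3-methyl-4-oxobutanoyl]oxazolidin-2-one, via imide lithium Z-enolate 10 (not isolated), via ketone lithium Z-enolate 11 (not isolated)
Conditions: LiN(iPr)2 (2.2 equiv), THF, −78 °C; then Fe(acac)3 (2.2 equiv), THF, −78 °C → rt
Reagents that add atoms: none
Why: Both carbonyl compounds are converted by LiN(iPr)2 into their lithium Z-enolates 10 and 11, and single-electron oxidation by trivalent iron (Fe(acac)3) within the mixed enolate aggregate gives an α-carbonyl radical that is captured by the second enolate, the resulting ketyl-type radical anion being oxidized by the second equivalent of Fe(acac)3 to the 1,4-dicarbonyl compound 12. The closest known reaction type is the intermolecular oxidative heterocoupling of N-acyloxazolidinone enolates with ketone enolates mediated by Fe(acac)3 or copper carboxylates, for which 3-arylpropanoyl imides and propiophenones are typical partners; no ring is closed. C8 is controlled by the auxiliary: bond formation on the face of the chelated Z-enolate opposite to the benzyl group of the (R)-oxazolidinone, the same sense as in alkylations of such enolates, should give the S configuration. C8' is set by simple diastereoselection between the two prochiral enolate carbons and is expected to be the less selective centre, so the wanted (2S,3S) isomer is to be separated by chromatography, and because C8' is α to the aryl ketone the unwanted epimer can be returned to the mixture by base-mediated equilibration while the imide α-hydrogen is shielded by allylic strain. The step needs cross- over homocoupling, which the electronic difference between the acyl-stabilized, chelated imide enolate and the more electron-rich aryl ketone enolate should secure, since only one of them is oxidized readily and the other serves as radical acceptor; a small excess of the cheaper ketone 9 supports it. The benzyl ethers and the electron-rich rings A and B are inert to the mild oxidant.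

Step 7
Reactants: 12 the coupled keto imide
Product: 13 (2S,3S)-2-[4-(benzyloxy)-3-methoxybenzyl]-4-[4-(benzyloxy)-3,5-dimethoxyphenyl]-3-methylbutane-1,4-diol (C4 carbinol epimers)
Conditions: LiBH4, THF/MeOH, 0 °C → rt
Reagents that add atoms: none
Why: LiBH4 reductive cleavage of the N-acyloxazolidinone gives the primary C9 alcohol and frees the auxiliary for reuse while the aryl ketone is reduced to the C7' carbinol (either order converges on 13, also through a transient lactone), and C8 and C8' should stay untouched because hydride addition to the ketone is faster than enolization.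

Step 8
Reactants: 13 the diol
Product: 14 (2S,3S)-2-[4-(benzyloxy)-3-methoxybenzyl]-4-[4-(benzyloxy)-3,5-dimethoxyphenyl]-3-methylbutane-1,4-diyl diacetate (C4 epimers)
Conditions: Ac2O, pyridine, DMAP (cat.), CH2Cl2, rt
Reagents that add atoms: acetic anhydride, CC(=O)OC(C)=O
Why: DMAP-catalysed acylation converts the primary and the secondary benzylic hydroxyl group into acetates, the first being the acetate of the target and the second an activated leaving group for hydrogenolysis.

Step 9
Reactants: 14 the diacetate
Product: 15 (2S,3R)-2-(4-hydroxy-3-methoxybenzyl)-4-(4-hydroxy-3,5-dimethoxyphenyl)-3-methylbutyl acetate (target, CID53359578)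
Conditions: H2 (1 atm), Pd/C (10% palladium on carbon), EtOAc/AcOH, rt
Reagents that add atoms: none
Why: Palladium-catalysed hydrogenolysis should cleave the two aryl benzyl ethers and the benzylic C7'–O bond of the electron-rich ring B (benzylic acetate hydrogenolysis, as used to remove benzylic oxygen in lignan aldol adducts), while the non-benzylic primary acetate and the two stereocentres, neither of which is benzylic, are not affected.

## Compound list

1 | dihydroferulic acid, 3-(4-hydroxy-3-methoxyphenyl)propanoic acid | COc1cc(CCC(=O)O)ccc1O | starting material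
2 | benzyl 3-[4-(benzyloxy)-3-methoxyphenyl]propanoate | COc1cc(CCC(=O)OCc2ccccc2)ccc1OCc1ccccc1 | intermediate
3 | 3-[4-(benzyloxy)-3-methoxyphenyl]propanoic acid | COc1cc(CCC(=O)O)ccc1OCc1ccccc1 | intermediate
4 | 3-[4-(benzyloxy)-3-methoxyphenyl]propanoic pivalic anhydride | COc1cc(CCC(=O)OC(=O)C(C)(C)C)ccc1OCc1ccccc1 | intermediate
5 | (R)-4-benzyl-3-{3-[4-(benzyloxy)-3-methoxyphenyl]propanoyl}oxazolidin-2-one | COc1cc(CCC(=O)N2C(=O)OC[C@H]2Cc2ccccc2)ccc1OCc1ccccc1 | intermediate
6 | syringaldehyde, 4-hydroxy-3,5-dimethoxybenzaldehyde | COc1cc(C=O)cc(OC)c1O | starting material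
7 | 4-(benzyloxy)-3,5-dimethoxybenzaldehyde | COc1cc(C=O)cc(OC)c1OCc1ccccc1 | intermediate
8 | 1-[4-(benzyloxy)-3,5-dimethoxyphenyl]propan-1-ol (racemic) | CCC(O)c1cc(OC)c(OCc2ccccc2)c(OC)c1 | intermediate
9 | 1-[4-(benzyloxy)-3,5-dimethoxyphenyl]propan-1-one | CCC(=O)c1cc(OC)c(OCc2ccccc2)c(OC)c1 | intermediate
10 | lithium Z-enolate of imide 5 | [Li+].COc1cc(C/C=C(\[O-])N2C(=O)OC[C@H]2Cc2ccccc2)ccc1OCc1ccccc1 | intermediate
11 | lithium Z-enolate of ketone 9 | [Li+].C/C=C(\[O-])c1cc(OC)c(OCc2ccccc2)c(OC)c1 | intermediate
12 | (R)-4-benzyl-3-[(2S,3S)-2-[4-(benzyloxy)-3-methoxybenzyl]-4-[4-(benzyloxy)-3,5-dimethoxyphenyl]-3-methyl-4-oxobutanoyl]oxazolidin-2-one | COc1cc(C[C@H](C(=O)N2C(=O)OC[C@H]2Cc2ccccc2)[C@H](C)C(=O)c2cc(OC)c(OCc3ccccc3)c(OC)c2)ccc1OCc1ccccc1 | intermediate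
13 | (2S,3S)-2-[4-(benzyloxy)-3-methoxybenzyl]-4-[4-(benzyloxy)-3,5-dimethoxyphenyl]-3-methylbutane-1,4-diol, C4 epimers | COc1cc(C[C@H](CO)[C@H](C)C(O)c2cc(OC)c(OCc3ccccc3)c(OC)c2)ccc1OCc1ccccc1 | intermediate
14 | (2S,3S)-2-[4-(benzyloxy)-3-methoxybenzyl]-4-[4-(benzyloxy)-3,5-dimethoxyphenyl]-3-methylbutane-1,4-diyl diacetate, C4 epimers | COc1cc(C[C@H](COC(C)=O)[C@H](C)C(OC(C)=O)c2cc(OC)c(OCc3ccccc3)c(OC)c2)ccc1OCc1ccccc1 | intermediate
15 | (2S,3R)-2-(4-hydroxy-3-methoxybenzyl)-4-(4-hydroxy-3,5-dimethoxyphenyl)-3-methylbutyl acetate | COc1cc(C[C@H](COC(C)=O)[C@H](C)Cc2cc(OC)c(O)c(OC)c2)ccc1O | target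

## Step count

Total step count: 9 steps.
Longest linear sequence: 7 steps (steps 3, 4, 5, 6, 7, 8, 9 from syringaldehyde 6).

## Three steps most likely to fail

**Step 6 (key step).** What may go wrong: poor simple diastereoselection at C8' in the radical–enolate bond formation, and competing homocoupling of either enolate, so that little of the (2S,3S) isomer is obtained.

Fallback: it changes the approach. C8' is set first by reagent-controlled crotylboration, C8 afterwards by substrate-controlled lactone alkylation, and the bond that joins the halves is C7–C8. It sets out from aldehyde 7 and comes back to the route at diol 13.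
- Brown crotylboration of 7 with (Z)-crotyl-B(Ipc)2 of the (+)-Ipc2BOMe series (THF, −78 °C; NaOH/H2O2) should give the syn homoallylic alcohol (1R,2S)-1-[4-(benzyloxy)-3,5-dimethoxyphenyl]-2-methylbut-3-en-1-ol F1.
- Hydroboration–oxidation of the vinyl group (9-BBN, THF; NaOH/H2O2) should give (1R,2S)-1-[4-(benzyloxy)-3,5-dimethoxyphenyl]-2-methylbutane-1,4-diol F2.
- Oxidative lactonization (TEMPO cat., PhI(OAc)2, CH2Cl2) should give the cis lactone (4S,5R)-5-[4-(benzyloxy)-3,5-dimethoxyphenyl]-4-methyldihydrofuran-2(3H)-one F3.
- Enolate alkylation (LiN(iPr)2, THF, −78 °C; then purchased 4-(benzyloxy)-3-methoxybenzyl bromide) is expected to occur on the face opposite to the 4-methyl and 5-aryl groups and give (3S,4S,5R)-3-[4-(benzyloxy)-3-methoxybenzyl]-5-[4-(benzyloxy)-3,5-dimethoxyphenyl]-4-methyldihydrofuran-2(3H)-one F4.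
- LiAlH4 (THF, 0 °C) should open F4 to diol 13, here as a single C7' epimer.

**Step 7.** What may go wrong: hydride attack at the ring carbonyl of the hindered, α-branched imide (opening of the auxiliary instead of its release), and enolization at C8' before the ketone is reduced.

Fallback: the auxiliary is removed by intramolecular acyl transfer instead of direct hydride attack. It sets out from 12 and comes back at 13.
- Zn(BH4)2 (Et2O, 0 °C) should reduce only the ketone and give (R)-4-benzyl-3-[(2S,3S)-2-[4-(benzyloxy)-3-methoxybenzyl]-4-[4-(benzyloxy)-3,5-dimethoxyphenyl]-4-hydroxy-3-methylbutanoyl]oxazolidin-2-one F5.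
- With DBU (cat.) in CH2Cl2 the hydroxyl group of F5 should acylate itself on the exocyclic carbonyl and expel the auxiliary, giving (3S,4S)-3-[4-(benzyloxy)-3-methoxybenzyl]-5-[4-(benzyloxy)-3,5-dimethoxyphenyl]-4-methyldihydrofuran-2(3H)-one (C5 epimers) F6. Its 3,4-trans arrangement is also the thermodynamically preferred one.
- LiAlH4 (THF, 0 °C) should give 13.

**Step 9.** What may go wrong: incomplete hydrogenolysis of the benzylic C7'–O bond, or its ionization on the catalyst to a quinone methide that tautomerizes to a styrene and so erodes the configuration at C8'.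

Fallback: the benzylic oxygen is removed by ionic hydride transfer before the phenols are set free. It sets out from 14 and comes back at 15.
- Ionic hydrogenation (Et3SiH, BF3·OEt2, CH2Cl2, −40 °C) captures the benzylic cation with hydride while both phenols are still benzylated, so no quinone methide can form. It should give (2S,3R)-2-[4-(benzyloxy)-3-methoxybenzyl]-4-[4-(benzyloxy)-3,5-dimethoxyphenyl]-3-methylbutyl acetate F7.
- Plain hydrogenolysis of the two benzyl ethers (H2, Pd/C, EtOAc, rt) should give 15.

## Further compounds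

F1 | step 6 | (1R,2S)-1-[4-(benzyloxy)-3,5-dimethoxyphenyl]-2-methylbut-3-en-1-ol | C=C[C@H](C)[C@@H](O)c1cc(OC)c(OCc2ccccc2)c(OC)c1
F2 | step 6 | (1R,2S)-1-[4-(benzyloxy)-3,5-dimethoxyphenyl]-2-methylbutane-1,4-diol | OCC[C@H](C)[C@@H](O)c1cc(OC)c(OCc2ccccc2)c(OC)c1
F3 | step 6 | (4S,5R)-5-[4-(benzyloxy)-3,5-dimethoxyphenyl]-4-methyldihydrofuran-2(3H)-one | O=C1C[C@H](C)[C@H](c2cc(OC)c(OCc3ccccc3)c(OC)c2)O1
F4 | step 6 | (3S,4S,5R)-3-[4-(benzyloxy)-3-methoxybenzyl]-5-[4-(benzyloxy)-3,5-dimethoxyphenyl]-4-methyldihydrofuran-2(3H)-one | COc1cc(C[C@@H]2C(=O)O[C@@H](c3cc(OC)c(OCc4ccccc4)c(OC)c3)[C@H]2C)ccc1OCc1ccccc1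
F5 | step 7 | (R)-4-benzyl-3-[(2S,3S)-2-[4-(benzyloxy)-3-methoxybenzyl]-4-[4-(benzyloxy)-3,5-dimethoxyphenyl]-4-hydroxy-3-methylbutanoyl]oxazolidin-2-one, C4 epimers | COc1cc(C[C@H](C(=O)N2C(=O)OC[C@H]2Cc2ccccc2)[C@H](C)C(O)c2cc(OC)c(OCc3ccccc3)c(OC)c2)ccc1OCc1ccccc1
F6 | step 7 | (3S,4S)-3-[4-(benzyloxy)-3-methoxybenzyl]-5-[4-(benzyloxy)-3,5-dimethoxyphenyl]-4-methyldihydrofuran-2(3H)-one, C5 epimers | COc1cc(C[C@@H]2C(=O)OC(c3cc(OC)c(OCc4ccccc4)c(OC)c3)[C@H]2C)ccc1OCc1ccccc1
F7 | step 9 | (2S,3R)-2-[4-(benzyloxy)-3-methoxybenzyl]-4-[4-(benzyloxy)-3,5-dimethoxyphenyl]-3-methylbutyl acetate | COc1cc(C[C@H](COC(C)=O)[C@H](C)Cc2cc(OC)c(OCc3ccccc3)c(OC)c2)ccc1OCc1ccccc1
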